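**Retrosynthetic overview**
- The skeleton is cut at C7–C8. The unit C14H2=C7(–C6 of the six-membered ring)–C8H(O-angelate) is a 2-substituted allylic ester whose sp2 carbon hangs on the cyclohexane, i.e. the retron of an alkenylchromium addition to an aldehyde; this feature makes the key step possible.
- Key disconnection: ligand-controlled Ni/Cr (Nozaki–Hiyama–Kishi) union of the fully functionalised ring enol triflate 11 with 4-methylpent-3-enal 13. One operation should give the whole C15 skeleton, the exocyclic methylene in its final position and the C8 stereocentre.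
- Ring half: the cyclohexane is taken from (R)-carvone (its C5 becomes C6, its isopropenyl carbon becomes C7 via acetyl and enol triflate). C1–O (hydroxylation, Mitsunobu inversion) and C2–O (Luche) are set first; the first new ring, the C3–C4 oxirane, follows by OH-directed epoxidation.
- After the coupling only the C8 angelate and the second new ring, the C10–C11 oxirane (Shi epoxidation), remain.

Key step: step 9

Remark: labels follow bisabolane numbering (ring C1 = CH–OAc, C2 = CH–O-angelate, C3 = C–CH3, C4 = oxirane CH, C5 = CH2, C6 = CH bearing the side chain; side chain C7(=C14H2)–C8–C9–C10–C11); for step 9 the ligand enantiomer is assumed to be the one whose chromium complex adds to the Re face of 13, to be confirmed on a model aldehyde.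

**Route**

Step 1
Reactants: 1 (R)-(−)-carvone
Product: 3 trans-6-hydroxycarvone (5S,6S), via potassium dienolate 2 (not isolated)
Conditions: KHMDS, THF, −78 °C; then Davis oxaziridine, −78 °C; aq. NH4Cl
Reagents that add atoms: 2-(phenylsulfonyl)-3-phenyloxaziridine (Davis oxaziridine), O=S(=O)(c1ccccc1)N1OC1c1ccccc1
Why: Kinetic α′-deprotonation gives the cross-conjugated dienolate, and Davis enolate hydroxylation should occur at C6 anti to the adjacent isopropenyl group, giving the 5,6-trans ketol.

Step 2
Reactants: 3 trans-6-hydroxycarvone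
Product: 4 cis-6-acetoxycarvone (1R,6S acetate)
Conditions: PPh3, DIAD, AcOH, toluene, 0 °C → rt
Reagents that add atoms: acetic acid, CC(=O)O
Why: Mitsunobu esterification displaces the alkoxyphosphonium by SN2 with inversion at the carbonyl-activated carbon, turning the trans ketol into the contra-steric cis acetate that the all-cis ring needs.

Step 3
Reactants: 4 cis-6-acetoxycarvone
Product: 5 all-cis allylic alcohol (1R,2S,6S)-2-hydroxy-3-methyl-6-(prop-1-en-2-yl)cyclohex-3-en-1-yl acetate
Conditions: NaBH4, CeCl3·7H2O, MeOH, −78 °C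
Reagents that add atoms: none
Why: Luche reduction is 1,2-selective, and hydride should attack axially on the face anti to the pseudo-axial α-acetoxy group (axial attack and Felkin–Anh reinforce each other), placing the new OH cis to the acetate.

Step 4
Reactants: 5 all-cis allylic alcohol
Product: 6 all-cis epoxy alcohol (oxirane O, OH, OAc and isopropenyl on one face)
Conditions: VO(acac)2 (cat.), t-BuOOH, CH2Cl2, 0 °C → rt
Reagents that add atoms: tert-butyl hydroperoxide, CC(C)(C)OO
Why: Vanadium-catalysed hydroxyl-directed epoxidation delivers oxygen to the trisubstituted ring alkene syn to the allylic OH, setting both oxirane carbons, and should leave the non-allylic isopropenyl alkene untouched.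

Step 5
Reactants: 6 all-cis epoxy alcohol
Product: 7 epoxy angelate (C2 angelate, C1 acetate, isopropenyl on C6)
Conditions: angelic acid, 2,4,6-trichlorobenzoyl chloride, Et3N, toluene, rt; then 6, 75 °C
Reagents that add atoms: angelic acid, C/C=C(/C)C(=O)O
Why: Yamaguchi-type mixed-anhydride esterification without a nucleophilic catalyst should acylate the hindered secondary alcohol without Z→E isomerisation of the angelate; no stereocentre is touched.

Step 6
Reactants: 7 epoxy angelate
Product: 9 methyl ketone (acetyl on C6), via secondary ozonide 8 (not isolated)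
Conditions: O3, CH2Cl2, −78 °C (Sudan Red 7B end point); then Me2S, −78 °C → rt
Reagents that add atoms: ozone, [O-][O+]=O
Why: Ozonolysis should select the electron-rich 1,1-disubstituted alkene over the electron-poor angelate C=C, and the neutral reductive work-up spares the base-sensitive β-acetoxy ketone and its α-stereocentre.

Step 7
Reactants: 9 methyl ketone
Product: 11 enol triflate (1-triflyloxyvinyl group on C6), via potassium methyl-side enolate 10 (not isolated)
Conditions: KHMDS, THF, −78 °C; then Comins' reagent, −78 °C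
Reagents that add atoms: N-(5-chloro-2-pyridyl)bis(trifluoromethanesulfonimide) (Comins' reagent), Clc1ccc(nc1)N(S(=O)(=O)C(F)(F)F)S(=O)(=O)C(F)(F)F
Why: Kinetic deprotonation by the hindered amide base occurs at the CH3 group and O-sulfonylation at −78 °C traps the terminal enolate, so the ring methine should be neither epimerised nor used for E1cB loss of acetate.

Step 8
Reactants: 12 4-methylpent-3-en-1-ol
Product: 13 4-methylpent-3-enal
Conditions: Dess–Martin periodinane, NaHCO3, CH2Cl2, 0 °C; filtered solution used at once
Reagents that add atoms: none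
Why: Buffered Dess–Martin oxidation converts the homoallylic alcohol into the β,γ-unsaturated aldehyde without moving the double bond into conjugation.

Step 9
Reactants: 11 enol triflate; 13 4-methylpent-3-enal
Product: 15 allylic alcohol (8S), via alkenylchromium(III) species 14 (not isolated)
Conditions: CrCl2, chiral oxazoline–sulfonamide ligand, Et3N, NiCl2 (cat.), THF–MeCN, rt; aq. sodium serinate work-up
Reagents that add atoms: none
Why: Ni(0), formed from NiCl2 by CrCl2, inserts into the C7–OTf bond of 11 and transmetallates to Cr(III); the alkenylchromium 14 then adds to the aldehyde carbon of 13 inside the chiral chromium–sulfonamide complex, forming C7–C8 and the chromium alkoxide of 15. The closest known reaction type is the asymmetric Nozaki–Hiyama–Kishi coupling of 2-triflyloxy- or 2-halo-1-alkenes with aliphatic aldehydes to give 2-substituted allylic alcohols. No ring is closed. The one new stereocentre, C8, is set by the chiral ligand on chromium (Re-face addition to 13 gives 8S), i.e. by reagent control, because the nearest resident stereocentre (ring C6) is separated from C8 by the sp2 carbon C7. The step needs chemoselectivity (aldehyde over acetate, angelate and oxirane; no enolisation or conjugation of the β,γ-unsaturated aldehyde; no elimination of the ring acetate), which the non-basic, weakly nucleophilic organochromium(III) secures together with the fact that the enol triflate is the only C(sp2)–X bond in 11. The position of the alkene is fixed because the C–Cr bond sits on C7 of the pre-formed C7=C14H2 unit.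

Step 10
Reactants: 15 allylic alcohol
Product: 16 bis-angelate (prenyl alkene still present)
Conditions: angelic acid, 2,4,6-trichlorobenzoyl chloride, Et3N, toluene, rt; then 15, 75 °C
Reagents that add atoms: angelic acid, C/C=C(/C)C(=O)O
Why: The same mixed-anhydride angeloylation as in step 5 acylates the secondary allylic alcohol with retention at C8, since the C8–O bond is not broken.

Step 11
Reactants: 16 bis-angelate
Product: 17 target compound
Conditions: L-fructose-derived Shi ketone (ent-Shi ketone, cat.), Oxone, K2CO3, Bu4NHSO4, Na2B4O7/EDTA buffer, MeCN–dimethoxymethane–H2O, 0 °C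
Reagents that add atoms: potassium peroxymonosulfate (active component of Oxone), [K+].[O-]S(=O)(=O)OO
Why: In the Shi epoxidation the electrophilic chiral dioxirane should react only with the electron-rich trisubstituted prenyl alkene (not with the angelates or the 1,1-disubstituted alkene next to an allylic ester), and the L-series ketone sets the (S)-oxirane carbon C10 by reagent control through the spiro transition state.

**Compound list**

1 | (R)-(−)-carvone | C=C(C)[C@@H]1CC=C(C)C(=O)C1 | starting material
2 | potassium cross-conjugated dienolate of carvone | C=C(C)[C@@H]1CC=C(C)C([O-])=C1.[K+] | intermediate (not isolated)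
3 | trans-6-hydroxycarvone, (5S,6S)-6-hydroxy-2-methyl-5-(prop-1-en-2-yl)cyclohex-2-en-1-one | C=C(C)[C@@H]1CC=C(C)C(=O)[C@H]1O | intermediate
4 | cis-6-acetoxycarvone, (1R,6S)-3-methyl-2-oxo-6-(prop-1-en-2-yl)cyclohex-3-en-1-yl acetate | C=C(C)[C@@H]1CC=C(C)C(=O)[C@@H]1OC(C)=O | intermediate
5 | (1R,2S,6S)-2-hydroxy-3-methyl-6-(prop-1-en-2-yl)cyclohex-3-en-1-yl acetate (OH, OAc, isopropenyl all cis) | C=C(C)[C@@H]1CC=C(C)[C@H](O)[C@@H]1OC(C)=O | intermediate
6 | (1R,2R,3R,4S,6S)-2-hydroxy-1-methyl-4-(prop-1-en-2-yl)-7-oxabicyclo[4.1.0]heptan-3-yl acetate (all-cis epoxy alcohol) | C=C(C)[C@@H]1C[C@@H]2O[C@]2(C)[C@H](O)[C@@H]1OC(C)=O | intermediate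
7 | (1S,2R,3R,4S,6S)-3-acetoxy-1-methyl-4-(prop-1-en-2-yl)-7-oxabicyclo[4.1.0]heptan-2-yl (Z)-2-methylbut-2-enoate | C=C(C)[C@@H]1C[C@@H]2O[C@]2(C)[C@H](OC(=O)/C(C)=C\C)[C@@H]1OC(C)=O | intermediate
8 | secondary ozonide (3-methyl-1,2,4-trioxolan-3-yl group in place of the isopropenyl group of 7) | CC1(OCOO1)[C@@H]1C[C@@H]2O[C@]2(C)[C@H](OC(=O)/C(C)=C\C)[C@@H]1OC(C)=O | intermediate (not isolated)
9 | (1S,2R,3R,4R,6S)-3-acetoxy-4-acetyl-1-methyl-7-oxabicyclo[4.1.0]heptan-2-yl (Z)-2-methylbut-2-enoate | CC(=O)[C@@H]1C[C@@H]2O[C@]2(C)[C@H](OC(=O)/C(C)=C\C)[C@@H]1OC(C)=O | intermediate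
10 | potassium enolate of 9 on the methyl side | C=C([O-])[C@@H]1C[C@@H]2O[C@]2(C)[C@H](OC(=O)/C(C)=C\C)[C@@H]1OC(C)=O.[K+] | intermediate (not isolated)
11 | (1S,2R,3R,4R,6S)-3-acetoxy-1-methyl-4-[1-(trifluoromethylsulfonyloxy)vinyl]-7-oxabicyclo[4.1.0]heptan-2-yl (Z)-2-methylbut-2-enoate | C=C(OS(=O)(=O)C(F)(F)F)[C@@H]1C[C@@H]2O[C@]2(C)[C@H](OC(=O)/C(C)=C\C)[C@@H]1OC(C)=O | intermediate
12 | 4-methylpent-3-en-1-ol | CC(C)=CCCO | starting material
13 | 4-methylpent-3-enal | CC(C)=CCC=O | intermediate
14 | alkenylchromium(III) dichloride from 11 (chiral ligand omitted) | C=C([Cr](Cl)Cl)[C@@H]1C[C@@H]2O[C@]2(C)[C@H](OC(=O)/C(C)=C\C)[C@@H]1OC(C)=O | intermediate (not isolated)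
15 | (1S,2R,3R,4S,6S)-3-acetoxy-4-[(3S)-3-hydroxy-6-methylhepta-1,5-dien-2-yl]-1-methyl-7-oxabicyclo[4.1.0]heptan-2-yl (Z)-2-methylbut-2-enoate | C=C([C@H](CC=C(C)C)O)[C@@H]1C[C@@H]2O[C@]2(C)[C@H](OC(=O)/C(C)=C\C)[C@@H]1OC(C)=O | intermediate
16 | (1S,2R,3R,4S,6S)-3-acetoxy-1-methyl-4-{(3S)-6-methyl-3-[(Z)-2-methylbut-2-enoyloxy]hepta-1,5-dien-2-yl}-7-oxabicyclo[4.1.0]heptan-2-yl (Z)-2-methylbut-2-enoate | C=C([C@H](CC=C(C)C)OC(=O)/C(C)=C\C)[C@@H]1C[C@@H]2O[C@]2(C)[C@H](OC(=O)/C(C)=C\C)[C@@H]1OC(C)=O | intermediate
17 | (1S,2R,3R,4S,6S)-3-acetoxy-4-{(3S)-4-[(2S)-3,3-dimethyloxiran-2-yl]-3-[(Z)-2-methylbut-2-enoyloxy]but-1-en-2-yl}-1-methyl-7-oxabicyclo[4.1.0]heptan-2-yl (Z)-2-methylbut-2-enoate, CNP0118696.1 | C=C([C@H](C[C@@H]1OC1(C)C)OC(=O)/C(C)=C\C)[C@@H]1C[C@@H]2O[C@]2(C)[C@H](OC(=O)/C(C)=C\C)[C@@H]1OC(C)=O | target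

**Step count**

Total steps: 11. Longest linear sequence: 10 (steps 1–7 and 9–11 from 1; step 8 is the one-step side branch).

**Steps most likely to fail**

1. Step 7. The methyl-side enolate may equilibrate to the ring-side enolate, which would expel the anti-periplanar β-acetate (E1cB) or epimerise C6. Fallback without any ketone enolate: from ketone 9, condensation with 1,2-bis(tert-butyldimethylsilyl)hydrazine (cat. Sc(OTf)3) should give the N-silyl hydrazone F1. Iodine and 1,1,3,3-tetramethylguanidine in THF at 0 °C (Barton vinyl iodide synthesis) should convert it into the 2-iodo-1-alkene F2 with loss of N2. F2 is coupled with 13 under the Ni/Cr conditions of step 9, and the route is rejoined at 15.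

2. Step 9. Ligand control of the aldehyde face may be eroded by the α-branched alkenyl group, or the aldehyde may drift into conjugation before it is consumed. Fallback that sets C8 by ketone reduction: from 11 and 13, a ligand-free Ni/Cr coupling (CrCl2, cat. NiCl2, DMF) should give 15 together with its C8 epimer F3. Dess–Martin oxidation of the mixture gives the cross-conjugated enone F4. Corey–Bakshi–Shibata reduction with the (R)-oxazaborolidine and catecholborane at −78 °C (alkenyl as the large group) should return 15 as the 8S alcohol.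

3. Step 2. The alkoxyphosphonium of the α-ketol may enolise or eliminate before acetate attacks, so inversion could be incomplete. Fallback that avoids the ketol: from 1, LDA/TMSCl gives the trimethylsilyl dienol ether F5. NBS at −78 °C should brominate C6 anti to the isopropenyl group to give trans-6-bromocarvone F6. SN2 displacement with caesium acetate/18-crown-6 inverts C6 and rejoins the route at 4.

Further compounds
F1 | step 7 | N-(tert-butyldimethylsilyl)hydrazone of ketone 9 | CC(=NN[Si](C)(C)C(C)(C)C)[C@@H]1C[C@@H]2O[C@]2(C)[C@H](OC(=O)/C(C)=C\C)[C@@H]1OC(C)=O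
F2 | step 7 | 2-iodo-1-alkene (1-iodovinyl group on C6 in place of the triflate of 11) | C=C(I)[C@@H]1C[C@@H]2O[C@]2(C)[C@H](OC(=O)/C(C)=C\C)[C@@H]1OC(C)=O
F3 | step 9 | (8R)-epimer of 15 | C=C([C@@H](CC=C(C)C)O)[C@@H]1C[C@@H]2O[C@]2(C)[C@H](OC(=O)/C(C)=C\C)[C@@H]1OC(C)=O
F4 | step 9 | cross-conjugated enone (C8 ketone of 15) | C=C(C(=O)CC=C(C)C)[C@@H]1C[C@@H]2O[C@]2(C)[C@H](OC(=O)/C(C)=C\C)[C@@H]1OC(C)=O
F5 | step 2 | carvone trimethylsilyl dienol ether | C=C(C)[C@@H]1CC=C(C)C(O[Si](C)(C)C)=C1
F6 | step 2 | trans-6-bromocarvone | C=C(C)[C@@H]1CC=C(C)C(=O)[C@H]1Br
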